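The winter run reads 20 % product after 15.0 h with 13 µM of added ligand, and this flask holds 17 µM. I need its standing at 25 h.

all flasks: substrate 10 mM; gas phase 2.8 mM (held); catalyst 10 µM

| run | added ligand | remark | time |
|---|---|---|---|
| spring | 8.5 µM | run made earlier |  |
| winter | 13 µM | run made earlier |  |
| flask | 17 µM |  | 25 h |

| run | time / h | product / % | substrate / % |
|---|---|---|---|
| spring | 4.00 | 4 | 97 |
| spring | 8.00 | 10 | 92 |
| spring | 12.0 | 17 | 83 |
| spring | 15.0 | 23 | 79 |
| winter | 4.00 | 3 | 100 |
| winter | 8.00 | 12 | 89 |
| winter | 12.0 | 14 | 83 |
| winter | 15.0 | 20 | 81 |

(scatter of a reading: 1.5 percentage points)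

- the product standing at 25 h, as a percentage of the substrate charged
- concentration of dissolved gas in solution at 25 h, in percent of saturation

- at the start none of the gas is dissolved
- reactions considered so far: gas phase <-> dissolved gas; substrate + dissolved gas + catalyst <-> catalyst + product; catalyst + added ligand <-> idle complex

The gas is held, so I keep the books on the substrate. One entry is product and the other is substrate left. At the last reading they add up to 102 % in the spring run and 101 % in the winter run. With a scatter of 1.5 percentage points per reading, I open no third entry.

Now the product entry. No gas is dissolved at the start, and both runs begin slowly. A line through the mean readings at 4.00 h and 15.0 h meets zero product at a lag of 1.86 h. Past the lag I take the rate as proportional to substrate, so the integral is closed: the substrate share left is exp(−k(t − lag)).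

The last readings give k as 0.0199 /h in the spring run and 0.0170 /h in the winter run. The ligand steps are similar, 4.50 µM and then 4.00 µM, so I apply the same ratio once more. That gives this flask's clock constant, its pseudo-first-order constant past the lag: 0.0145 /h. This is a soft reading, resting on scattered points.

Over 23.1 h my books close at 28.5 % product and 71.5 % substrate. I reckon no gas figure.

The forecast, holding that “There is no stoichiometric cliff, so binding is weak”, gives 31 % product and 92 % of saturation.

The flask gives 29.1 % product and 82.8 % of saturation, with 71 % of the substrate left.

    gas phase ⇌ dissolved gas, rate k1*(csat - [dissolved gas]) (kL = 0.200 /h)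
    substrate + dissolved gas + catalyst ⇌ catalyst + product (K = 260 /M, k = 1.80 × 10⁶ /M²/h)
    catalyst + added ligand ⇌ idle complex (K = 21000 /M, k = 79000 /M/h)

My constant gives 5.83 % at 6.0 h, where the neighbouring flask reads 6.86 %. But this flask is not at rest at 25 h. At ten times that time, the constant gives 97.3 %, while the flask stands lower, at 42.1 % product. So the clock serves at 25 h but not at 250 h. Over that stretch, dissolved gas climbs from 2.32 mM to 2.80 mM. Substrate falls from 70.9 % to 57.9 %, while catalyst stays at 76.5 % of its charge.

(The runs were computed for an exercise; the scatter is artificial.)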